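The target's two ring A aroyl carbons (C1, C4) are disconnected from the meso C2–C3 pair, whose carbons each carry a ring B benzyl group (benzylic carbons C5, C6). The key step exploits this symmetric C2–C3 unit: its two aroyl groups sit as if added to one face of a Z-alkene. In one operation a twofold Zweifel olefination moves C2 and C3 from boron onto two 1-arylvinyl groups with retention, forming C1–C2 and C3–C4. The alkenes of the resulting diene are masked ring A ketones. The precursor is the meso 2,3-bis(pinacolboronate) of 1,4-bis(4-benzyloxyphenyl)butane, made by syn-diboration, plus a cold-generated 1-(2,4-dibenzyloxyphenyl)vinyllithium.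

Key step: step 6

Remark: the target is the meso (2R,3S) diastereomer and the route is built for it. All six phenols are carried as benzyl ethers because they come off under neutral conditions. The vinyllithium is made by iodine–lithium exchange at −78 °C, so it is never warmed beside the ortho benzyloxy group and brings no sulfinate into the iodination.

Step 1
Reactants: 1 4-(benzyloxy)benzyl chloride; 2 acetylene
Product: 4 1,4-bis(4-(benzyloxy)phenyl)but-2-yne, via bis(bromomagnesio)acetylene 3 (not isolated)
Conditions: HC≡CH (1.0 equiv), EtMgBr (2.0 equiv), Et2O, 35 °C; then CuBr·SMe2 (10 mol%), 1 (2.1 equiv), THF, 0 → 50 °C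
Reagents that add atoms: none
Why: Copper-catalysed coupling of an alkynyl Grignard reagent with a benzylic halide, run at both ends of the acetylene dianion equivalent 3, should join two electron-rich benzylic chlorides to the future C2–C3 carbons without creating a stereocentre.

Step 2
Reactants: 4 1,4-bis(4-(benzyloxy)phenyl)but-2-yne
Product: 5 (Z)-1,4-bis(4-(benzyloxy)phenyl)but-2-ene
Conditions: H2 (1 atm), Pd/CaCO3 poisoned with Pb(OAc)2, quinoline, EtOAc, rt, stopped after one equivalent of H2
Reagents that add atoms: none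
Why: Lindlar semihydrogenation delivers H2 to one face of the alkyne on the Pd/CaCO3–Pb(OAc)2 surface and stops at the Z-alkene, and aryl benzyl ethers are not hydrogenolysed on this poisoned catalyst.

Step 3
Reactants: 5 (Z)-1,4-bis(4-(benzyloxy)phenyl)but-2-ene; 6 bis(pinacolato)diboron
Product: 7 meso-(2R,3S)-2,2'-(1,4-bis(4-(benzyloxy)phenyl)butane-2,3-diyl)bis(4,4,5,5-tetramethyl-1,3,2-dioxaborolane)
Conditions: 6 (1.3 equiv), Cs2CO3 (15 mol%), MeOH (5 equiv), THF, 70 °C
Reagents that add atoms: none
Why: Alkoxide-catalysed diboration (Lewis-base activation of B2pin2) adds both boryl groups to the same face of the alkene, so the Z geometry of 5 should be translated stereospecifically into the meso C2/C3 pair, which is where both stereocentres of the target are set.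

Step 4
Reactants: 8 1-(2,4-bis(benzyloxy)phenyl)ethan-1-one
Product: 9 (E)-(1-(2,4-bis(benzyloxy)phenyl)ethylidene)hydrazine
Conditions: N2H4·H2O (10 equiv), AcOH (cat.), EtOH, 80 °C
Reagents that add atoms: hydrazine (as monohydrate), NN
Why: Hydrazone condensation of the aryl methyl ketone with a large excess of hydrazine, which keeps azine formation down.

Step 5
Reactants: 9 (E)-(1-(2,4-bis(benzyloxy)phenyl)ethylidene)hydrazine
Product: 10 2,4-bis(benzyloxy)-1-(1-iodovinyl)benzene
Conditions: I2 (2.2 equiv), 1,1,3,3-tetramethylguanidine (6 equiv), THF, 0 °C → rt, dark; filtration through basic Al2O3, used within a day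
Reagents that add atoms: iodine, II
Why: Barton vinyl iodide synthesis: iodine oxidises the hydrazone to the diazoalkane, which is iodinated at carbon, loses N2 and then a methyl proton to the guanidine base, so only the 1-iodo-1-arylethene can form.

Step 6
Reactants: 10 2,4-bis(benzyloxy)-1-(1-iodovinyl)benzene; 7 meso-(2R,3S)-2,2'-(1,4-bis(4-(benzyloxy)phenyl)butane-2,3-diyl)bis(4,4,5,5-tetramethyl-1,3,2-dioxaborolane)
Product: 14 meso-(3R,4S)-3,4-bis(4-(benzyloxy)benzyl)-2,5-bis(2,4-bis(benzyloxy)phenyl)hexa-1,5-diene, via 1-arylvinyllithium 11 (not isolated), via dilithium bis(boronate) complex 12 (not isolated), via bis(β-iodoalkyl boronate) 13 (not isolated)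
Conditions: 10 (2.6 equiv), t-BuLi (5.2 equiv), THF/Et2O, −78 °C; 7 (1.0 equiv), −78 → −40 → −78 °C; I2 (3.0 equiv), THF/MeOH, −78 °C; NaOMe (6 equiv), MeOH, −78 → 0 °C; work-up and chromatography at or below 0 °C
Reagents that add atoms: none
Why: Proposed new method: each equivalent of 11 adds to one boron of 7 to give the bis(boronate) complex 12; iodine then attacks the terminal CH2 of each electron-rich vinyl group, the resulting iodonium or β-iodo benzylic cation triggers a 1,2-shift of C2 or C3 from boron to carbon to give 13, and methoxide adds to boron and induces anti elimination of boron and iodide, releasing the two 1,1-disubstituted alkenes. The closest known reaction is the Zweifel olefination of a single secondary pinacol boronic ester with a 1-substituted vinyllithium; its twofold use on a vicinal bis(boronate) is the new element, and twofold boronate-complex formation has an analogy in the double one-carbon homologation of vicinal bis(boronates) with halomethyllithium. No ring is closed. No new stereocentre appears in 14 (the boron-bearing quaternary carbons of 13 are transient and become sp2), and C2 and C3 keep their configuration because the migrating carbon stays bonded to boron until it bonds to carbon, so meso 7 should map onto meso 14. The step needs retention at both carbons, complete twofold complexation and attack of iodine on the vinyl π bonds only: the first is inherent in the concerted metallate shift, the second is driven by the excess of 11 and the brief warming to −40 °C, and the third is secured by the alkoxy-activated styrene-type π systems, which are far more nucleophilic than the C–B σ bonds or the benzyl ether rings. Boron keeps C2 and C3 non-acidic, so nothing can epimerise before the carbonyl groups exist.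

Step 7
Reactants: 14 meso-(3R,4S)-3,4-bis(4-(benzyloxy)benzyl)-2,5-bis(2,4-bis(benzyloxy)phenyl)hexa-1,5-diene
Product: 15 meso-(2R,3S)-2,3-bis(4-(benzyloxy)benzyl)-1,4-bis(2,4-bis(benzyloxy)phenyl)butane-1,4-dione
Conditions: OsO4 (5 mol%), NaIO4 (6 equiv), 2,6-lutidine (4 equiv), 1,4-dioxane/H2O 3:1, 0 °C → rt, started on the day 14 is made
Reagents that add atoms: osmium tetroxide (OsO4), O=[Os](=O)(=O)=O; sodium periodate (NaIO4), [Na+].[O-]I(=O)(=O)=O; water, O
Why: Lemieux–Johnson oxidation: OsO4 dihydroxylates each electron-rich 1,1-disubstituted alkene and periodate cleaves the glycol to the aryl ketone, the lutidine buffer keeping conditions mild enough that the now enolisable C2 and C3 should not epimerise, while beginning the cleavage cold on the day 14 is made leaves the 2,5-diaryl-1,5-diene no time for Cope rearrangement.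

Step 8
Reactants: 15 meso-(2R,3S)-2,3-bis(4-(benzyloxy)benzyl)-1,4-bis(2,4-bis(benzyloxy)phenyl)butane-1,4-dione
Product: 16 meso-(2R,3S)-1,4-bis(2,4-dihydroxyphenyl)-2,3-bis(4-hydroxybenzyl)butane-1,4-dione (CNP0406969.1)
Conditions: H2 (1 atm), Pd/C (10 wt% Pd), EtOAc/MeOH 1:1, rt
Reagents that add atoms: none
Why: Catalytic hydrogenolysis of the six aryl benzyl ethers over Pd/C runs under neutral conditions, so C2 and C3 should not epimerise and no acid-induced furan formation can occur, while the ortho- and para-oxygenated aryl ketones are poor substrates for carbonyl reduction.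

Compound list
1 | 4-(benzyloxy)benzyl chloride | ClCc1ccc(OCc2ccccc2)cc1 | starting material
2 | acetylene (ethyne) | C#C | starting material
3 | bis(bromomagnesio)acetylene (ethyne-1,2-diylbis(magnesium bromide)) | Br[Mg]C#C[Mg]Br | intermediate (not isolated)
4 | 1,4-bis(4-(benzyloxy)phenyl)but-2-yne | C(C#CCc1ccc(OCc2ccccc2)cc1)c1ccc(OCc2ccccc2)cc1 | intermediate
5 | (Z)-1,4-bis(4-(benzyloxy)phenyl)but-2-ene | C(/C=C\Cc1ccc(OCc2ccccc2)cc1)c1ccc(OCc2ccccc2)cc1 | intermediate
6 | bis(pinacolato)diboron | CC1(C)OB(OC1(C)C)B1OC(C)(C)C(C)(C)O1 | starting material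
7 | meso-(2R,3S)-2,2'-(1,4-bis(4-(benzyloxy)phenyl)butane-2,3-diyl)bis(4,4,5,5-tetramethyl-1,3,2-dioxaborolane) | CC1(C)OB(OC1(C)C)[C@@H](Cc1ccc(OCc2ccccc2)cc1)[C@@H](Cc1ccc(OCc2ccccc2)cc1)B1OC(C)(C)C(C)(C)O1 | intermediate
8 | 1-(2,4-bis(benzyloxy)phenyl)ethan-1-one | CC(=O)c1ccc(OCc2ccccc2)cc1OCc1ccccc1 | starting material
9 | (E)-(1-(2,4-bis(benzyloxy)phenyl)ethylidene)hydrazine | C/C(=N\N)c1ccc(OCc2ccccc2)cc1OCc1ccccc1 | intermediate
10 | 2,4-bis(benzyloxy)-1-(1-iodovinyl)benzene | C=C(I)c1ccc(OCc2ccccc2)cc1OCc1ccccc1 | intermediate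
11 | (1-(2,4-bis(benzyloxy)phenyl)vinyl)lithium | [Li]C(=C)c1ccc(OCc2ccccc2)cc1OCc1ccccc1 | intermediate (not isolated)
12 | dilithium bis(boronate) complex: each boron of 7 additionally carries one 1-(2,4-bis(benzyloxy)phenyl)vinyl group, meso configuration at C2/C3 retained | [Li+].[Li+].C=C(c1ccc(OCc2ccccc2)cc1OCc1ccccc1)[B-]1(OC(C)(C)C(C)(C)O1)[C@@H](Cc1ccc(OCc2ccccc2)cc1)[C@@H](Cc1ccc(OCc2ccccc2)cc1)[B-]1(OC(C)(C)C(C)(C)O1)C(=C)c1ccc(OCc2ccccc2)cc1OCc1ccccc1 | intermediate (not isolated)
13 | (3R,4S)-3,4-bis(4-(benzyloxy)benzyl)-2,5-bis(2,4-bis(benzyloxy)phenyl)-1,6-diiodo-2,5-bis(4,4,5,5-tetramethyl-1,3,2-dioxaborolan-2-yl)hexane, mixture of epimers at the boron-bearing C2 and C5 | ICC(c1ccc(OCc2ccccc2)cc1OCc1ccccc1)(B1OC(C)(C)C(C)(C)O1)[C@@H](Cc1ccc(OCc2ccccc2)cc1)[C@@H](Cc1ccc(OCc2ccccc2)cc1)C(CI)(c1ccc(OCc2ccccc2)cc1OCc1ccccc1)B1OC(C)(C)C(C)(C)O1 | intermediate (not isolated)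
14 | meso-(3R,4S)-3,4-bis(4-(benzyloxy)benzyl)-2,5-bis(2,4-bis(benzyloxy)phenyl)hexa-1,5-diene | C=C(c1ccc(OCc2ccccc2)cc1OCc1ccccc1)[C@@H](Cc1ccc(OCc2ccccc2)cc1)[C@@H](Cc1ccc(OCc2ccccc2)cc1)C(=C)c1ccc(OCc2ccccc2)cc1OCc1ccccc1 | intermediate
15 | meso-(2R,3S)-2,3-bis(4-(benzyloxy)benzyl)-1,4-bis(2,4-bis(benzyloxy)phenyl)butane-1,4-dione | O=C(c1ccc(OCc2ccccc2)cc1OCc1ccccc1)[C@@H](Cc1ccc(OCc2ccccc2)cc1)[C@@H](Cc1ccc(OCc2ccccc2)cc1)C(=O)c1ccc(OCc2ccccc2)cc1OCc1ccccc1 | intermediate
16 | meso-(2R,3S)-1,4-bis(2,4-dihydroxyphenyl)-2,3-bis(4-hydroxybenzyl)butane-1,4-dione | O=C(c1ccc(O)cc1O)[C@@H](Cc1ccc(O)cc1)[C@@H](Cc1ccc(O)cc1)C(=O)c1ccc(O)cc1O | target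

Total step count: 8 (the vinyllithium is generated inside step 6).
Longest linear sequence: 6 steps (1, 2, 3, 6, 7, 8); the second branch (steps 4 and 5) joins at step 6.

Steps most likely to fail

Step 6. Once the first boron has become an anionic, crowded borate, the neighbouring boron may not take up its vinyllithium. The reaction would then stop at mono-olefination, or the unreacted C–B bond would be lost by protodeboronation or iodinolysis. Fallback, from 7 back to 14: the two olefinations are run one after the other with isolation, each as the established Zweifel olefination of one secondary pinacol boronic ester. 7 in slight excess is treated with one equivalent of 11 (from 10 and t-BuLi at −78 °C), then I2/MeOH and NaOMe. This should give the racemic homoallylic boronic ester rac-2-((2R,3S)-3-(4-(benzyloxy)benzyl)-1-(4-(benzyloxy)phenyl)-4-(2,4-bis(benzyloxy)phenyl)pent-4-en-2-yl)-4,4,5,5-tetramethyl-1,3,2-dioxaborolane F1, in which the remaining boron sits beside a neutral alkene. F1 is isolated cold and put through the same sequence with a second portion of 11. Both migrations again proceed with retention, and the route is rejoined at 14.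

Step 3. Addition of the activated diboron to an unstrained internal alkene may stall, or the carbanionic intermediate may be protonated by methanol, which would give hydroboration instead of diboration. Fallback, from 5 back to 7: the mechanism is changed to oxidative addition and insertion at rhodium, with bis(catecholato)diboron and Rh(acac)(nbd)/1,4-bis(diphenylphosphino)butane in THF at rt. This type of catalysis is known to add syn to unstrained internal alkenes and should give the meso bis(catecholboronate) meso-(2R,3S)-2,2'-(1,4-bis(4-(benzyloxy)phenyl)butane-2,3-diyl)bis(1,3,2-benzodioxaborole) F2. F2 is transesterified with pinacol in THF at rt to return to 7.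

Step 5. Azine formation during condensation, geminal di-iodination, and solvolytic or photochemical loss of the electron-rich 1-iodoalkene during isolation may together leave too little 10. Fallback, from 8 back to 11: 8 is condensed with 2,4,6-triisopropylbenzenesulfonyl hydrazide (MeOH, cat. HCl, rt) to the crystalline, storable (E)-N'-(1-(2,4-bis(benzyloxy)phenyl)ethylidene)-2,4,6-triisopropylbenzenesulfonohydrazide F3. A Shapiro reaction (n-BuLi 2.0 equiv, THF, −78 → 0 °C until N2 evolution ends, then back to −78 °C) delivers 11 directly in the flask of step 6. Extra iodine is then needed there to cover the lithium 2,4,6-triisopropylbenzenesulfinate that is carried along.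

Further compounds
F1 | step 6 | rac-2-((2R,3S)-3-(4-(benzyloxy)benzyl)-1-(4-(benzyloxy)phenyl)-4-(2,4-bis(benzyloxy)phenyl)pent-4-en-2-yl)-4,4,5,5-tetramethyl-1,3,2-dioxaborolane (one enantiomer drawn) | C=C(c1ccc(OCc2ccccc2)cc1OCc1ccccc1)[C@@H](Cc1ccc(OCc2ccccc2)cc1)[C@@H](Cc1ccc(OCc2ccccc2)cc1)B1OC(C)(C)C(C)(C)O1
F2 | step 3 | meso-(2R,3S)-2,2'-(1,4-bis(4-(benzyloxy)phenyl)butane-2,3-diyl)bis(1,3,2-benzodioxaborole) | B1(Oc2ccccc2O1)[C@@H](Cc1ccc(OCc2ccccc2)cc1)[C@@H](Cc1ccc(OCc2ccccc2)cc1)B1Oc2ccccc2O1
F3 | step 5 | (E)-N'-(1-(2,4-bis(benzyloxy)phenyl)ethylidene)-2,4,6-triisopropylbenzenesulfonohydrazide | C/C(=N\NS(=O)(=O)c1c(C(C)C)cc(C(C)C)cc1C(C)C)c1ccc(OCc2ccccc2)cc1OCc1ccccc1
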